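## Retrosynthetic overview

1. The strategy rests on ring A: C1' carbinol, C2'(CH3)=C3', C4' ketone, C5'H2 and C6' quaternary with CH3 and CH2O. Its para oxygens on C1' and C4', the C2'=C3' bond and the cis relation of the C6' CH2O group to the side-chain carbon on C1' are read as the bridged lactone of a 3-hydroxy-2-pyrone cycloadduct.
2. Late disconnections: two 2-(trimethylsilyl)ethyl (TMSE) esters and the C4' ketone; C3–C4 of the dienoic acid (Stille, stannane 23 + iodide 26); the C6' CH2O–HMG ester (alkynyl diol 14 + half ester 21, HMG centre from enzymatic desymmetrisation).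
3. Diol 14 comes from γ-lactone 11 by lactol formation and alkynylation; 11 comes from bicyclic adduct 9 by aldehyde reduction and transfer of the bridge carbonyl to the new CH2OH.
4. Key disconnection: 9 is cut into 3-hydroxy-4-methyl-2-pyrone 7 and methacrolein 8, across C1'–C6' and C4'–C5'.
5. Ring order: pyrone ring (step 4), carbocyclic ring A as a bicyclo[2.2.2] lactone (step 5), a temporary γ-lactone (step 6) that is opened again in step 9.

Key step: step 5

The pseudo-enantiomer of the cinchona catalyst is chosen so that adduct 9 is formed in the absolute sense drawn.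

## Route

Step 1
Reactants: 1 diethyl 2-methyl-3-oxobutanedioate (diethyl oxalpropionate); 2 allyl bromide
Product: 3 diethyl 2-methyl-3-oxo-2-(prop-2-en-1-yl)butanedioate (racemic)
Conditions: K2CO3, acetone, reflux
Reagents that add atoms: none
Why: Alkylation of a doubly stabilised β-keto ester enolate with an allylic bromide (SN2); any O-allyl enol ether should converge on 3 by Claisen rearrangement at reflux, and the racemic quaternary carbon later becomes sp2.

Step 2
Reactants: 3 diethyl 2-methyl-3-oxo-2-(prop-2-en-1-yl)butanedioate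
Product: 4 3-methyl-2-oxohex-5-enoic acid (racemic)
Conditions: 2 M aq. HCl, 90 °C
Reagents that add atoms: water, O
Why: Acidic hydrolysis of both esters followed by decarboxylation of the β-keto acid (oxalacetic ester route to α-keto acids); acid is used because hydroxide would cleave the oxalyl ketone by retro-Claisen reaction.

Step 3
Reactants: 4 3-methyl-2-oxohex-5-enoic acid
Product: 5 3-methyl-2,5-dioxopentanoic acid (racemic; expected to sit largely in cyclic lactol forms, used crude)
Conditions: O3, CH2Cl2, −78 °C; then Me2S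
Reagents that add atoms: ozone, O=[O+][O-]
Why: Ozonolysis with reductive work-up cleaves the only alkene to the aldehyde.

Step 4
Reactants: 5 3-methyl-2,5-dioxopentanoic acid
Product: 7 3-hydroxy-4-methyl-2H-pyran-2-one, via 3-acetoxy-4-methyl-2H-pyran-2-one 6 (not isolated)
Conditions: Ac2O, NaOAc, 120 °C; then MeOH, HCl (cat.), rt
Reagents that add atoms: none
Why: Cyclodehydration of a δ-oxo acid to an enol lactone under Perkin-type conditions: enol acetylation of the C2 ketone blocks closure through that oxygen (furan formation), the carboxyl closes on the aldehyde carbon and loss of acetic acid gives the aromatic 2-pyrone, whose enol acetate is then cleaved by acid-catalysed transesterification.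

Step 5
Reactants: 7 3-hydroxy-4-methyl-2H-pyran-2-one; 8 methacrolein
Product: 9 (1S,4R,8R)-4-hydroxy-5,8-dimethyl-3-oxo-2-oxabicyclo[2.2.2]oct-5-ene-8-carbaldehyde (exo adduct: formyl on the side of the lactone bridge)
Conditions: 9-O-benzylcupreidine or 9-O-benzylcupreine (10 mol%, the one found in a two-run screen to give 9), EtOAc, −20 °C
Reagents that add atoms: none
Why: The quinuclidine nitrogen of the catalyst deprotonates the 3-OH of 7 and its 6'-OH hydrogen-bonds the formyl oxygen of 8, so the oxidopyrone (an electron-rich 1-oxido diene, C3=C4–C5=C6) adds through C6 to the β-CH2 of methacrolein and the resulting enolate closes onto C3, either as a concerted asynchronous [4+2] or as a vinylogous Michael–aldol pair. The closest known reaction type is the cinchona-base-catalysed asymmetric Diels–Alder reaction of 3-hydroxy-2-pyrones with α,β-unsaturated carbonyl dienophiles, including α-substituted ones that place a quaternary carbon next to the carbinol bridgehead. Carbocyclic ring A is closed across the pyrone by suprafacial bonding at C3 and C6 (seen stepwise, a 6-(enolexo)-exo-trig aldol closure), which forms C1'–C6' and C4'–C5' and leaves the old O1–C2(=O) unit as the lactone bridge. The bridgehead centres C1 and C4 are tied to each other by the bridge and their absolute sense is set by the face of the ion-paired oxidopyrone that the catalyst leaves open, while C8 is set by exo placement of the formyl group (methyl endo), favoured by the α-methyl group and by the hydrogen bond to the catalyst. The step needs regioselectivity (the formyl-bearing carbon bonded to C3), exo selectivity and facial selectivity; the first follows from the polarisation of the 3-oxido diene (largest HOMO coefficient at C6) against the β-carbon of the enal, and the other two rest on the catalyst pocket and on low temperature, which suppresses retro-aldol equilibration.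

Step 6
Reactants: 9 exo-formyl adduct
Product: 11 (3aS,5S,7aR)-5,7a-dihydroxy-3a,7-dimethyl-3a,4,5,7a-tetrahydroisobenzofuran-1(3H)-one (cis-fused γ-lactone; 5-OH on the lactone face), via bridged hydroxymethyl lactone 10 (not isolated)
Conditions: NaBH4, MeOH/THF, −40 → 0 °C
Reagents that add atoms: none
Why: Chemoselective borohydride reduction of the aldehyde (fast at low temperature, before retro-aldol) gives an exo CH2O– next to the bridge carbonyl, which takes over the acyl group (translactonisation, 5-exo-trig) to give the less strained cis-fused γ-lactone; no stereocentre is touched and the acyl transfer is only possible for the exo isomer.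

Step 7
Reactants: 11 lactone diol
Product: 12 (3aS,5S,7aR)-5-[(tert-butyldimethylsilyl)oxy]-7a-hydroxy-3a,7-dimethyl-3a,4,5,7a-tetrahydroisobenzofuran-1(3H)-one
Conditions: TBSCl, imidazole, DMF, rt
Reagents that add atoms: tert-butyldimethylsilyl chloride, CC(C)(C)[Si](C)(C)Cl
Why: Silyl ether formation is selective for the secondary allylic C4'-OH over the hindered tertiary α-hydroxy-lactone OH.

Step 8
Reactants: 12 silylated lactone
Product: 13 (3aS,5S,7aR)-5-[(tert-butyldimethylsilyl)oxy]-3a,7-dimethyl-1,3,3a,4,5,7a-hexahydroisobenzofuran-1,7a-diol (lactol, mixture at C1)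
Conditions: i-Bu2AlH (2.5 equiv), CH2Cl2, −78 °C; then aq. potassium sodium tartrate
Reagents that add atoms: none
Why: Partial reduction of a γ-lactone to the lactol with i-Bu2AlH at −78 °C, where the tetrahedral aluminate is stable; the tertiary OH consumes one equivalent as its aluminate.

Step 9
Reactants: 13 lactol
Product: 14 (1R,4S,6S)-4-[(tert-butyldimethylsilyl)oxy]-1-ethynyl-6-(hydroxymethyl)-2,6-dimethylcyclohex-2-en-1-ol
Conditions: dimethyl (1-diazo-2-oxopropyl)phosphonate, K2CO3, MeOH, 0 °C → rt
Reagents that add atoms: dimethyl (1-diazo-2-oxopropyl)phosphonate, COP(=O)(OC)C(=[N+]=[N-])C(C)=O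
Why: Seyferth–Gilbert homologation in its Ohira–Bestmann form on the hydroxy-aldehyde tautomer of the lactol: the alkylidene carbene rearranges by 1,2-hydrogen shift to the terminal alkyne and ring opening frees the C6' CH2OH; C1' is fully substituted and cannot epimerise.

Step 10
Reactants: 15 3-hydroxy-3-methylpentanedioic acid (HMG acid)
Product: 16 dimethyl 3-hydroxy-3-methylpentanedioate
Conditions: MeOH, H2SO4 (cat.), reflux
Reagents that add atoms: methanol, CO
Why: Fischer esterification of both carboxyl groups; the tertiary alcohol is inert.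

Step 11
Reactants: 16 dimethyl 3-hydroxy-3-methylpentanedioate
Product: 17 (3S)-3-hydroxy-5-methoxy-3-methyl-5-oxopentanoic acid
Conditions: pig liver esterase, aq. phosphate buffer (pH 7.5), rt
Reagents that add atoms: water, O
Why: Enzymatic desymmetrisation of a prochiral diester: pig liver esterase is known to hydrolyse one enantiotopic ester group of this diester to the (S)-half ester, which sets the HMG stereocentre.

Step 12
Reactants: 17 (S)-half ester
Product: 18 1-tert-butyl 5-methyl (3R)-3-hydroxy-3-methylpentanedioate
Conditions: tert-butyl 2,2,2-trichloroacetimidate, CH2Cl2/cyclohexane, rt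
Reagents that add atoms: tert-butyl 2,2,2-trichloroacetimidate, CC(C)(C)OC(=N)C(Cl)(Cl)Cl
Why: tert-Butyl ester formation with the trichloroacetimidate, which the carboxylic acid itself protonates, so the tertiary alcohol is left alone; the acid arm is masked so that the ester on the other arm can be exchanged.

Step 13
Reactants: 18 tert-butyl methyl diester
Product: 19 (3R)-5-tert-butoxy-3-hydroxy-3-methyl-5-oxopentanoic acid
Conditions: LiOH (1.1 equiv), THF/H2O, 0 °C; then dil. HCl
Reagents that add atoms: lithium hydroxide, [Li+].[OH-]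
Why: Saponification selective for the methyl ester, the tert-butyl ester being shielded from hydroxide; the stereocentre is kept because the two arms stay different.

Step 14
Reactants: 19 tert-butyl hydrogen ester
Product: 20 1-tert-butyl 5-[2-(trimethylsilyl)ethyl] (3R)-3-hydroxy-3-methylpentanedioate
Conditions: 2-(trimethylsilyl)ethanol, EDC·HCl, DMAP (cat.), CH2Cl2, 0 °C → rt
Reagents that add atoms: 2-(trimethylsilyl)ethanol, C[Si](C)(C)CCO
Why: Steglich esterification (carbodiimide, DMAP) of the free acid; the tertiary alcohol is not acylated.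

Step 15
Reactants: 20 tert-butyl TMSE diester
Product: 21 (3S)-3-hydroxy-3-methyl-5-oxo-5-[2-(trimethylsilyl)ethoxy]pentanoic acid
Conditions: TFA/CH2Cl2 (1:4), 0 °C
Reagents that add atoms: none
Why: Acidolysis of the tert-butyl ester (loss of isobutene) in cold TFA, which the TMSE ester and the tertiary alcohol should tolerate; the free acid now sits on the arm that must be bound to ring A.

Step 16
Reactants: 14 alkynyl diol; 21 HMG mono-TMSE ester
Product: 22 [(1S,2R,5S)-5-[(tert-butyldimethylsilyl)oxy]-2-ethynyl-2-hydroxy-1,3-dimethylcyclohex-3-en-1-yl]methyl 2-(trimethylsilyl)ethyl (3S)-3-hydroxy-3-methylpentanedioate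
Conditions: EDC·HCl, DMAP, CH2Cl2, 0 °C → rt
Reagents that add atoms: none
Why: Steglich esterification of the only primary alcohol (the neopentyl-type CH2OH on C6'); both tertiary alcohols are too hindered to compete.

Step 17
Reactants: 22 alkynyl HMG ester
Product: 23 (E)-vinylstannane: 22 with the ethynyl group on C1' replaced by (E)-2-(tributylstannyl)ethenyl
Conditions: Bu3SnH, PdCl2(PPh3)2 (2 mol%), THF, 0 °C
Reagents that add atoms: tributyltin hydride, CCCC[SnH](CCCC)CCCC
Why: Palladium-catalysed syn-hydrostannylation of the terminal alkyne; the fully substituted propargylic carbon steers tin to the terminal carbon and gives the (E)-vinylstannane, which sets the 4E geometry.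

Step 18
Reactants: 24 but-2-ynoic acid
Product: 25 (Z)-3-iodobut-2-enoic acid
Conditions: NaI, AcOH, 110 °C
Reagents that add atoms: sodium iodide, [Na+].[I-]
Why: Conjugate hydroiodination of the ynoic acid with NaI/AcOH, which is known to give the (Z)-3-iodo acid (iodine cis to CO2H); this sets the 2Z geometry.

Step 19
Reactants: 25 (Z)-3-iodobut-2-enoic acid
Product: 26 2-(trimethylsilyl)ethyl (Z)-3-iodobut-2-enoate
Conditions: 2-(trimethylsilyl)ethanol, PPh3, DIAD, THF, 0 °C
Reagents that add atoms: 2-(trimethylsilyl)ethanol, C[Si](C)(C)CCO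
Why: Mitsunobu esterification under neutral conditions, chosen to avoid Z/E isomerisation of the β-iodo enoate by nucleophilic catalysts.

Step 20
Reactants: 23 (E)-vinylstannane; 26 TMSE (Z)-3-iodobut-2-enoate
Product: 27 fully protected dienoate: 23 with the stannyl group replaced by the (Z)-C(CH3)=CH–CO2CH2CH2SiMe3 unit (2Z,4E-dienoate; C4'-OTBS; two TMSE esters)
Conditions: Pd2(dba)3 (cat.), AsPh3, copper iodide (CuI, cat.), DMF, rt
Reagents that add atoms: none
Why: Stille coupling of vinylstannane and vinyl iodide forms C3–C4 with retention at both alkenes, giving the 2Z,4E-dienoate; the free tertiary alcohols, the silyl ether and the TMSE esters are inert.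

Step 21
Reactants: 27 fully protected dienoate
Product: 28 C4' alcohol: 27 with free C4'-OH
Conditions: HF·pyridine, pyridine, THF, 0 °C → rt
Reagents that add atoms: none
Why: Fluoride-mediated cleavage of the allylic TBS ether with buffered HF·pyridine, which does not attack the tetraalkylsilane of the TMSE esters.

Step 22
Reactants: 28 C4' alcohol
Product: 29 bis-TMSE ester of the target (C4' ketone)
Conditions: activated MnO2, CH2Cl2, rt
Reagents that add atoms: none
Why: MnO2 oxidation of the secondary allylic alcohol to the enone, selective over the tertiary alcohols; it removes the C4' stereocentre and is run while the C6' CH2O group is acylated, so no oxa-Michael closure onto C2' can occur.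

Step 23
Reactants: 29 bis-TMSE ester
Product: 30 (2Z,4E)-5-[(1R,6S)-6-({[(3R)-4-carboxy-3-hydroxy-3-methylbutanoyl]oxy}methyl)-1-hydroxy-2,6-dimethyl-4-oxocyclohex-2-en-1-yl]-3-methylpenta-2,4-dienoic acid (target)
Conditions: TBAF, THF, 0 °C → rt; then dil. HCl (pH 3)
Reagents that add atoms: none
Why: Fluoride-induced β-elimination (ethene and Me3SiF) cleaves both TMSE esters without hydrolytic conditions, so the hindered C6' CH2O ester should stay intact; mild acidification gives the diacid.

## Compound list

1 | diethyl 2-methyl-3-oxobutanedioate | CCOC(=O)C(C)C(=O)C(=O)OCC | starting material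
2 | allyl bromide | C=CCBr | starting material
3 | diethyl 2-methyl-3-oxo-2-(prop-2-en-1-yl)butanedioate | CCOC(=O)C(C)(CC=C)C(=O)C(=O)OCC | intermediate
4 | 3-methyl-2-oxohex-5-enoic acid | C=CCC(C)C(=O)C(=O)O | intermediate
5 | 3-methyl-2,5-dioxopentanoic acid | O=CCC(C)C(=O)C(=O)O | intermediate
6 | 3-acetoxy-4-methyl-2H-pyran-2-one | CC(=O)OC1=C(C)C=COC1=O | intermediate
7 | 3-hydroxy-4-methyl-2H-pyran-2-one | CC1=C(O)C(=O)OC=C1 | intermediate
8 | methacrolein | CC(=C)C=O | starting material
9 | (1S,4R,8R)-4-hydroxy-5,8-dimethyl-3-oxo-2-oxabicyclo[2.2.2]oct-5-ene-8-carbaldehyde | CC1=C[C@@H]2C[C@@](C)(C=O)[C@@]1(O)C(=O)O2 | intermediate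
10 | (1S,4R,8S)-4-hydroxy-8-(hydroxymethyl)-5,8-dimethyl-2-oxabicyclo[2.2.2]oct-5-en-3-one | CC1=C[C@@H]2C[C@@](C)(CO)[C@@]1(O)C(=O)O2 | intermediate
11 | (3aS,5S,7aR)-5,7a-dihydroxy-3a,7-dimethyl-3a,4,5,7a-tetrahydroisobenzofuran-1(3H)-one | CC1=C[C@@H](O)C[C@@](C)(COC2=O)[C@]12O | intermediate
12 | (3aS,5S,7aR)-5-[(tert-butyldimethylsilyl)oxy]-7a-hydroxy-3a,7-dimethyl-3a,4,5,7a-tetrahydroisobenzofuran-1(3H)-one | CC1=C[C@@H](O[Si](C)(C)C(C)(C)C)C[C@@](C)(COC2=O)[C@]12O | intermediate
13 | (3aS,5S,7aR)-5-[(tert-butyldimethylsilyl)oxy]-3a,7-dimethyl-1,3,3a,4,5,7a-hexahydroisobenzofuran-1,7a-diol | CC1=C[C@@H](O[Si](C)(C)C(C)(C)C)C[C@@](C)(COC2O)[C@]12O | intermediate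
14 | (1R,4S,6S)-4-[(tert-butyldimethylsilyl)oxy]-1-ethynyl-6-(hydroxymethyl)-2,6-dimethylcyclohex-2-en-1-ol | CC1=C[C@@H](O[Si](C)(C)C(C)(C)C)C[C@@](C)(CO)[C@@]1(O)C#C | intermediate
15 | 3-hydroxy-3-methylpentanedioic acid | CC(O)(CC(=O)O)CC(=O)O | starting material
16 | dimethyl 3-hydroxy-3-methylpentanedioate | COC(=O)CC(C)(O)CC(=O)OC | intermediate
17 | (3S)-3-hydroxy-5-methoxy-3-methyl-5-oxopentanoic acid | COC(=O)C[C@@](C)(O)CC(=O)O | intermediate
18 | 1-tert-butyl 5-methyl (3R)-3-hydroxy-3-methylpentanedioate | COC(=O)C[C@@](C)(O)CC(=O)OC(C)(C)C | intermediate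
19 | (3R)-5-tert-butoxy-3-hydroxy-3-methyl-5-oxopentanoic acid | OC(=O)C[C@@](C)(O)CC(=O)OC(C)(C)C | intermediate
20 | 1-tert-butyl 5-[2-(trimethylsilyl)ethyl] (3R)-3-hydroxy-3-methylpentanedioate | C[Si](C)(C)CCOC(=O)C[C@@](C)(O)CC(=O)OC(C)(C)C | intermediate
21 | (3S)-3-hydroxy-3-methyl-5-oxo-5-[2-(trimethylsilyl)ethoxy]pentanoic acid | C[Si](C)(C)CCOC(=O)C[C@@](C)(O)CC(=O)O | intermediate
22 | [(1S,2R,5S)-5-[(tert-butyldimethylsilyl)oxy]-2-ethynyl-2-hydroxy-1,3-dimethylcyclohex-3-en-1-yl]methyl 2-(trimethylsilyl)ethyl (3S)-3-hydroxy-3-methylpentanedioate | CC1=C[C@@H](O[Si](C)(C)C(C)(C)C)C[C@@](C)(COC(=O)C[C@](C)(O)CC(=O)OCC[Si](C)(C)C)[C@@]1(O)C#C | intermediate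
23 | (E)-vinylstannane (22 with (E)-2-(tributylstannyl)ethenyl on C1') | CC1=C[C@@H](O[Si](C)(C)C(C)(C)C)C[C@@](C)(COC(=O)C[C@](C)(O)CC(=O)OCC[Si](C)(C)C)[C@@]1(O)/C=C/[Sn](CCCC)(CCCC)CCCC | intermediate
24 | but-2-ynoic acid | CC#CC(=O)O | starting material
25 | (Z)-3-iodobut-2-enoic acid | C/C(I)=C/C(=O)O | intermediate
26 | 2-(trimethylsilyl)ethyl (Z)-3-iodobut-2-enoate | C/C(I)=C/C(=O)OCC[Si](C)(C)C | intermediate
27 | fully protected (2Z,4E)-dienoate (C4'-OTBS, two TMSE esters) | CC1=C[C@@H](O[Si](C)(C)C(C)(C)C)C[C@@](C)(COC(=O)C[C@](C)(O)CC(=O)OCC[Si](C)(C)C)[C@@]1(O)/C=C/C(C)=C\C(=O)OCC[Si](C)(C)C | intermediate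
28 | C4' alcohol (27 without the TBS group) | CC1=C[C@@H](O)C[C@@](C)(COC(=O)C[C@](C)(O)CC(=O)OCC[Si](C)(C)C)[C@@]1(O)/C=C/C(C)=C\C(=O)OCC[Si](C)(C)C | intermediate
29 | bis-TMSE ester of the target (C4' ketone) | CC1=CC(=O)C[C@@](C)(COC(=O)C[C@](C)(O)CC(=O)OCC[Si](C)(C)C)[C@@]1(O)/C=C/C(C)=C\C(=O)OCC[Si](C)(C)C | intermediate
30 | (2Z,4E)-5-[(1R,6S)-6-({[(3R)-4-carboxy-3-hydroxy-3-methylbutanoyl]oxy}methyl)-1-hydroxy-2,6-dimethyl-4-oxocyclohex-2-en-1-yl]-3-methylpenta-2,4-dienoic acid | CC1=CC(=O)C[C@@](C)(COC(=O)C[C@](C)(O)CC(=O)O)[C@@]1(O)/C=C/C(C)=C\C(=O)O | target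

## Step count

Total: 23 steps. Longest linear sequence: 15 steps (steps 1–9, 16, 17, 20–23).

## Steps most likely to fail, with fallbacks

**Step 5 (key cycloaddition).** The second C–C bond must form between two fully substituted carbons (pyrone C3 and the α-carbon of methacrolein). Slow closure lets the Michael adduct revert, and retro-aldol and re-closure of the adduct under the basic catalyst can erode exo and facial selectivity. The fallback replaces catalyst control by a covalently bound auxiliary and sets out from pyrone 7. Compound 7 would be combined under Et3N catalysis with 4-benzyl-3-methacryloyloxazolidin-2-one F1 (the enantiomer leading to 10, chosen by trial), made from 4-benzyloxazolidin-2-one, n-BuLi and methacryloyl chloride. Base-catalysed cycloaddition of 3-hydroxy-2-pyrones with chiral acrylimides is a known reaction type. The expected product is the exo-imide adduct F2, purified as one diastereomer by crystallisation or chromatography. NaBH4 in THF/H2O then cleaves the imide reductively to the bridged hydroxymethyl lactone 10, which translactonises as in step 6, and the route is rejoined at 11.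

**Step 4 (pyrone ring closure).** The keto aldehyde acid can close through the ketone (enol) oxygen onto the aldehyde carbon and aromatise to a furan-2-carboxylic acid, or oligomerise under hot acetylating conditions, before the carboxyl group closes the six-membered ring. The fallback masks the ketone before the aldehyde exists and sets out from keto acid 4. HC(OMe)3/MeOH/H2SO4 (cat.) converts 4 to methyl 2,2-dimethoxy-3-methylhex-5-enoate F3. LiOH saponification gives 2,2-dimethoxy-3-methylhex-5-enoic acid F4, and ozonolysis (O3; Me2S) gives 2,2-dimethoxy-3-methyl-5-oxopentanoic acid F5, in which only the carboxyl oxygen can reach the aldehyde. TsOH in refluxing toluene closes the pseudo-acid, dehydrates it and expels methanol from the ketal to give 3-methoxy-4-methyl-2H-pyran-2-one F6. BBr3 in CH2Cl2 then cleaves the methyl ether and returns the route at 7.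

**Step 9 (alkynylation of the lactol).** Only a small equilibrium amount of the open hydroxy aldehyde is present and it is flanked by two fully substituted carbons, so capture by the diazophosphonate anion may be slow. Meanwhile the tertiary α-hydroxy aldehyde can undergo base-induced α-ketol rearrangement. The fallback avoids the alkyne and both tin steps and sets out from lactol 13. Wittig methylenation with Ph3P=CH2 (Ph3PCH3Br, KOtBu, THF), a fast and irreversible trap for lactols, gives (1R,4S,6S)-4-[(tert-butyldimethylsilyl)oxy]-1-ethenyl-6-(hydroxymethyl)-2,6-dimethylcyclohex-2-en-1-ol F7. Steglich esterification of F7 with half ester 21 gives the vinyl HMG ester F8. A Heck reaction of F8 with iodide 26 (Pd(OAc)2, Ag2CO3, DMF, 50 °C) then forms the C3–C4 bond. β-Hydride elimination can only run towards C4, because C1' carries no hydrogen, so the (2Z,4E)-dienoate is expected and the route is rejoined at 27.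

## Further compounds

F1 | step 5 | 4-benzyl-3-methacryloyloxazolidin-2-one (one enantiomer; configuration of the auxiliary not encoded in the SMILES of F1 and F2) | C=C(C)C(=O)N1C(=O)OCC1Cc1ccccc1
F2 | step 5 | exo-imide adduct (9 with the formyl group replaced by the N-acyl oxazolidinone) | CC1=C[C@@H]2C[C@@](C)(C(=O)N3C(=O)OCC3Cc3ccccc3)[C@@]1(O)C(=O)O2
F3 | step 4 | methyl 2,2-dimethoxy-3-methylhex-5-enoate | COC(=O)C(OC)(OC)C(C)CC=C
F4 | step 4 | 2,2-dimethoxy-3-methylhex-5-enoic acid | OC(=O)C(OC)(OC)C(C)CC=C
F5 | step 4 | 2,2-dimethoxy-3-methyl-5-oxopentanoic acid | OC(=O)C(OC)(OC)C(C)CC=O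
F6 | step 4 | 3-methoxy-4-methyl-2H-pyran-2-one | COC1=C(C)C=COC1=O
F7 | step 9 | (1R,4S,6S)-4-[(tert-butyldimethylsilyl)oxy]-1-ethenyl-6-(hydroxymethyl)-2,6-dimethylcyclohex-2-en-1-ol | CC1=C[C@@H](O[Si](C)(C)C(C)(C)C)C[C@@](C)(CO)[C@@]1(O)C=C
F8 | step 9 | vinyl HMG ester (22 with ethenyl in place of ethynyl) | CC1=C[C@@H](O[Si](C)(C)C(C)(C)C)C[C@@](C)(COC(=O)C[C@](C)(O)CC(=O)OCC[Si](C)(C)C)[C@@]1(O)C=C
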